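**Retrosynthetic overview**
1. The target is an ent-labd-7-en-15-oic acid with an axial 3-OAc and an axial C19 CH2OH. The C11–C12 bond is cut into two primary alkyl radicals, each drawn from a carboxylic acid one carbon longer: a decalin acid (CO2H on C11) and methyl hydrogen (R)-3-methylglutarate, which brings C12–C16 with C13 bought.
2. The decalin acid comes from cheap andrographolide by oxidative cleavage of its C12=C13 and C8=C17 double bonds. Rings A and B and the centres C4, C5, C9 and C10 are kept, the butenolide arm is discarded, and ring B gains a C8 ketone.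
3. Enabling feature: C11 (exocyclic CH2 on ring-B carbon C9) and C12 (CH2 next to the C13 methine) are both non-stereogenic primary sp3 carbons without heteroatoms. The bond between them can therefore be made by nickel-mediated union of two decarboxylatively generated primary radicals without touching C9 or C13.
4. After the union the C8 ketone becomes the C8 methyl/C7=C8 alkene (kinetic C7 enol triflate, Negishi methylation). Ring A is finished by inversion of C3 (oxidation, bulky-hydride reduction), acetylation, and release of O19 and the acid.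
5. Ring order: no carbocycle is built. Rings A and B come intact from andrographolide; the only ring made (step 1) and removed (step 8) is the temporary 1,3-dioxane of the 3,19-acetonide.

Key step: step 5

Remark: atom numbers are labdane numbers (ring A C1–C5/C10, ring B C5–C10, side chain C11–C16 on C9, C17 on C8, C18 methyl and C19 CH2O on C4, C20 on C10). The target is read as an ent-labdane whose C4, C5, C9 and C10 configurations are those of andrographolide and whose C3 oxygen is axial (inverted relative to andrographolide). Andrographolide and methyl hydrogen (R)-3-methylglutarate are taken as commercial.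

**Step 1**
Reactants: 1 andrographolide
Product: 2 3,19-O-isopropylideneandrographolide
Conditions: Me2C(OMe)2, PPTS (cat.), acetone, 40 °C
Reagents that add atoms: 2,2-dimethoxypropane COC(C)(C)OC
Why: Acid-catalysed transacetalisation (acetonide formation) should close a six-membered dioxane on the cis-disposed 1,3-diol (equatorial 3-OH, axial C19 CH2OH), while the C14 hydroxyl has no 1,3-partner and stays free; no stereocentre is touched.

**Step 2**
Reactants: 2 3,19-O-isopropylideneandrographolide
Product: 4 3,19-O-isopropylidene-8-oxo-13,14,15,16,17-pentanor-ent-labdan-12-oic acid, via keto aldehyde 3 (not isolated)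
Conditions: O3, CH2Cl2/MeOH, −78 °C; Me2S, −78 °C→rt; then NaClO2, NaH2PO4, 2-methyl-2-butene, tBuOH/H2O, 0 °C→rt
Reagents that add atoms: ozone [O-][O+]=O; sodium chlorite [Na+].[O-]Cl=O
Why: Ozonolysis with reductive work-up should cleave both C=C bonds to the C8 ketone and the C12 aldehyde, and Pinnick oxidation should take the aldehyde to the acid; C9 keeps its equatorial CH2 substituent, which is also the thermodynamically preferred arrangement next to the ketone.

**Step 3**
Reactants: 4 3,19-O-isopropylidene-8-oxo-13,14,15,16,17-pentanor-ent-labdan-12-oic acid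
Product: 5 1,3-dioxoisoindolin-2-yl 3,19-O-isopropylidene-8-oxo-13,14,15,16,17-pentanor-ent-labdan-12-oate
Conditions: N-hydroxyphthalimide, DIC, DMAP (cat.), CH2Cl2, rt
Reagents that add atoms: N-hydroxyphthalimide ON1C(=O)c2ccccc2C1=O
Why: Carbodiimide (Steglich-type) esterification of the primary carboxyl group should give the redox-active ester without affecting ketone or acetonide.

**Step 4**
Reactants: 6 (R)-5-methoxy-3-methyl-5-oxopentanoic acid (methyl hydrogen (R)-3-methylglutarate)
Product: 7 1-(1,3-dioxoisoindolin-2-yl) 5-methyl (3S)-3-methylpentanedioate (same spatial arrangement as 6; the descriptor changes by priority only)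
Conditions: N-hydroxyphthalimide, DIC, DMAP (cat.), CH2Cl2, rt
Reagents that add atoms: N-hydroxyphthalimide ON1C(=O)c2ccccc2C1=O
Why: Steglich-type esterification of the free carboxyl group; the stereocentre is β to the reacting carbonyl and cannot epimerise.

**Step 5**
Reactants: 5 1,3-dioxoisoindolin-2-yl 3,19-O-isopropylidene-8-oxo-13,14,15,16,17-pentanor-ent-labdan-12-oate and 7 1-(1,3-dioxoisoindolin-2-yl) 5-methyl (3S)-3-methylpentanedioate (threefold excess)
Product: 8 methyl (13R)-3,19-O-isopropylidene-8-oxo-17-nor-ent-labdan-15-oate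
Conditions: NiCl2·6H2O (20 mol%), 2,2':6',2''-terpyridine (20 mol%), AgNO3 (0.3 equiv), NMP, Mg(+)/RVC(−), constant current, rt
Reagents that add atoms: none
Why: Cathodic single-electron reduction of each N-hydroxyphthalimide ester gives a radical anion that loses phthalimide anion and CO2, so that 5 delivers the primary C11 radical and 7 the primary C12 radical; the terpyridine–nickel catalyst captures the two radicals in turn and reductive elimination from the dialkylnickel species forms the C11–C12 bond. The closest known reaction type is the nickel-electrocatalysed doubly decarboxylative C(sp3)–C(sp3) cross-coupling of two redox-active esters, the catalytic relative of a mixed Kolbe electrolysis. No ring is closed and no stereocentre is created: C9 and C13 flank the new bond but are never radical sites, so the configuration taken from 1 and bought with 6 is carried through unchanged. The step needs cross- over homo-coupling, which the excess of the cheap ester 7 and the like primary character of both radicals should secure, and chemoselectivity for the two redox-active esters over the C8 ketone, the methyl ester and the acetonide, which are reduced only at far more negative potential. Fast capture of the C11 radical by nickel should outrun its 1,2-acyl shift onto the C8 carbonyl. In this one operation the last carbon left from the degraded butenolide arm leaves as CO2 and the complete C12–C16 chain with its C13 stereocentre is attached.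

**Step 6**
Reactants: 8 methyl (13R)-3,19-O-isopropylidene-8-oxo-17-nor-ent-labdan-15-oate
Product: 10 methyl (13R)-3,19-O-isopropylidene-8-(trifluoromethylsulfonyloxy)-17-nor-ent-labd-7-en-15-oate, via potassium enolate 9 (not isolated)
Conditions: KHMDS (1.1 equiv), THF, −78 °C; PhNTf2, −78→0 °C
Reagents that add atoms: N-phenylbis(trifluoromethanesulfonimide) O=S(=O)(N(c1ccccc1)S(=O)(=O)C(F)(F)F)C(F)(F)F; potassium bis(trimethylsilyl)amide C[Si](C)(C)[N-][Si](C)(C)C.[K+] (its potassium stays only in intermediate 9)
Why: Kinetic deprotonation should occur at the unhindered C7 methylene rather than at the C9 methine beside quaternary C10 (and at the ketone rather than the far less acidic ester), and O-triflation of that enolate fixes the C7=C8 position (regioselective enol triflate formation).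

**Step 7**
Reactants: 10 methyl (13R)-3,19-O-isopropylidene-8-(trifluoromethylsulfonyloxy)-17-nor-ent-labd-7-en-15-oate
Product: 11 methyl (13R)-3,19-O-isopropylidene-ent-labd-7-en-15-oate
Conditions: MeZnCl, Pd(PPh3)4 (5 mol%), THF, 50 °C
Reagents that add atoms: methylzinc chloride C[Zn]Cl
Why: Negishi coupling (oxidative addition of the alkenyl triflate, transmetalation, reductive elimination) should install C17 on C8 with the alkene held at C7=C8; the organozinc tolerates the methyl ester and C9 is not touched.

**Step 8**
Reactants: 11 methyl (13R)-3,19-O-isopropylidene-ent-labd-7-en-15-oate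
Product: 12 methyl (3R,13R)-3,19-dihydroxy-ent-labd-7-en-15-oate (equatorial 3-OH)
Conditions: PPTS (cat.), MeOH, 40 °C
Reagents that add atoms: none
Why: Mild acid-catalysed transacetalisation to methanol removes the acetonide under conditions that should not migrate the trisubstituted alkene and cannot change the methyl ester.

**Step 9**
Reactants: 12 methyl (3R,13R)-3,19-dihydroxy-ent-labd-7-en-15-oate
Product: 13 methyl (3R,13R)-19-(tert-butyldimethylsilyloxy)-3-hydroxy-ent-labd-7-en-15-oate
Conditions: TBSCl (1.1 equiv), imidazole, CH2Cl2, 0 °C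
Reagents that add atoms: tert-butyldimethylsilyl chloride CC(C)(C)[Si](C)(C)Cl
Why: Silylation should select the primary C19 hydroxyl over the hindered secondary C3 hydroxyl beside quaternary C4.

**Step 10**
Reactants: 13 methyl (3R,13R)-19-(tert-butyldimethylsilyloxy)-3-hydroxy-ent-labd-7-en-15-oate
Product: 14 methyl (13R)-19-(tert-butyldimethylsilyloxy)-3-oxo-ent-labd-7-en-15-oate
Conditions: Dess–Martin periodinane, NaHCO3, CH2Cl2, rt
Reagents that add atoms: none
Why: Dess–Martin oxidation of the secondary alcohol; C4 is quaternary, so neither epimerisation nor β-elimination of the silyloxy group is possible.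

**Step 11**
Reactants: 14 methyl (13R)-19-(tert-butyldimethylsilyloxy)-3-oxo-ent-labd-7-en-15-oate
Product: 15 methyl (3S,13R)-19-(tert-butyldimethylsilyloxy)-3-hydroxy-ent-labd-7-en-15-oate (axial 3-OH)
Conditions: L-Selectride, THF, −78 °C; aq. NH4Cl
Reagents that add atoms: none
Why: The bulky trialkylborohydride should deliver hydride from the equatorial direction, since axial approach is blocked for it by the axial hydrogens on C1 and C5, giving the axial alcohol and thus inverting C3 relative to andrographolide; the ester is not reduced at −78 °C.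

**Step 12**
Reactants: 15 methyl (3S,13R)-19-(tert-butyldimethylsilyloxy)-3-hydroxy-ent-labd-7-en-15-oate
Product: 16 (3S,13R)-19-(tert-butyldimethylsilyloxy)-3-hydroxy-ent-labd-7-en-15-oic acid
Conditions: LiOH, THF/MeOH/H2O, rt; then 1 M HCl to pH 4
Reagents that add atoms: lithium hydroxide [Li+].[OH-]
Why: Saponification of the unhindered methyl ester before the acetate is introduced; the neopentyl TBS ether is stable and no base-sensitive stereocentre is present.

**Step 13**
Reactants: 16 (3S,13R)-19-(tert-butyldimethylsilyloxy)-3-hydroxy-ent-labd-7-en-15-oic acid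
Product: 18 (3S,13R)-3-acetoxy-19-(tert-butyldimethylsilyloxy)-ent-labd-7-en-15-oic acid, via mixed anhydride 17 (not isolated)
Conditions: Ac2O, DMAP, pyridine, CH2Cl2, rt; then aq. NaHCO3
Reagents that add atoms: acetic anhydride CC(=O)OC(C)=O; water O (hydrolysis of 17)
Why: DMAP-catalysed acylation should acetylate the axial 3-OH, while the carboxyl group is converted only transiently into its mixed acetic anhydride, which the aqueous bicarbonate work-up hydrolyses.

**Step 14**
Reactants: 18 (3S,13R)-3-acetoxy-19-(tert-butyldimethylsilyloxy)-ent-labd-7-en-15-oic acid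
Product: 19 (3S,4R,5S,9R,10S,13R)-3-acetoxy-19-hydroxylabd-7-en-15-oic acid (CNP0138726.1)
Conditions: HF·pyridine, pyridine/THF, 0 °C→rt
Reagents that add atoms: none
Why: Fluoride-mediated desilylation frees O19; the acetate should not migrate because the axial O3 and the axial C19 CH2O lie on opposite faces (antiperiplanar), and the alkene and the acid are inert to buffered HF.

**Compound list**
1 | andrographolide | O[C@@H]1CC[C@]2(C)[C@H](CCC(=C)[C@H]2C/C=C3/C(=O)OC[C@H]3O)[C@]1(C)CO | starting material
2 | 3,19-O-isopropylideneandrographolide | CC3(C)O[C@@H]1CC[C@]2(C)[C@H](CCC(=C)[C@H]2C/C=C4/C(=O)OC[C@H]4O)[C@]1(C)CO3 | intermediate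
3 | 3,19-O-isopropylidene-8-oxo-13,14,15,16,17-pentanor-ent-labdan-12-al (keto aldehyde) | CC3(C)O[C@@H]1CC[C@]2(C)[C@H](CCC(=O)[C@H]2CC=O)[C@]1(C)CO3 | intermediate
4 | 3,19-O-isopropylidene-8-oxo-13,14,15,16,17-pentanor-ent-labdan-12-oic acid | CC3(C)O[C@@H]1CC[C@]2(C)[C@H](CCC(=O)[C@H]2CC(=O)O)[C@]1(C)CO3 | intermediate
5 | 1,3-dioxoisoindolin-2-yl ester of 4 | CC3(C)O[C@@H]1CC[C@]2(C)[C@H](CCC(=O)[C@H]2CC(=O)ON4C(=O)c5ccccc5C4=O)[C@]1(C)CO3 | intermediate
6 | (R)-5-methoxy-3-methyl-5-oxopentanoic acid | COC(=O)C[C@H](C)CC(=O)O | starting material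
7 | 1-(1,3-dioxoisoindolin-2-yl) 5-methyl (3S)-3-methylpentanedioate | COC(=O)C[C@H](C)CC(=O)ON1C(=O)c2ccccc2C1=O | intermediate
8 | methyl (13R)-3,19-O-isopropylidene-8-oxo-17-nor-ent-labdan-15-oate | CC3(C)O[C@@H]1CC[C@]2(C)[C@H](CCC(=O)[C@H]2CC[C@@H](C)CC(=O)OC)[C@]1(C)CO3 | intermediate
9 | potassium C7=C8 enolate of 8 | CC3(C)O[C@@H]1CC[C@]2(C)[C@H](CC=C([O-])[C@H]2CC[C@@H](C)CC(=O)OC)[C@]1(C)CO3.[K+] | intermediate
10 | methyl (13R)-3,19-O-isopropylidene-8-(trifluoromethylsulfonyloxy)-17-nor-ent-labd-7-en-15-oate | CC3(C)O[C@@H]1CC[C@]2(C)[C@H](CC=C(OS(=O)(=O)C(F)(F)F)[C@H]2CC[C@@H](C)CC(=O)OC)[C@]1(C)CO3 | intermediate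
11 | methyl (13R)-3,19-O-isopropylidene-ent-labd-7-en-15-oate | CC3(C)O[C@@H]1CC[C@]2(C)[C@H](CC=C(C)[C@H]2CC[C@@H](C)CC(=O)OC)[C@]1(C)CO3 | intermediate
12 | methyl (3R,13R)-3,19-dihydroxy-ent-labd-7-en-15-oate (equatorial 3-OH) | O[C@@H]1CC[C@]2(C)[C@H](CC=C(C)[C@H]2CC[C@@H](C)CC(=O)OC)[C@]1(C)CO | intermediate
13 | methyl (3R,13R)-19-(tert-butyldimethylsilyloxy)-3-hydroxy-ent-labd-7-en-15-oate | O[C@@H]1CC[C@]2(C)[C@H](CC=C(C)[C@H]2CC[C@@H](C)CC(=O)OC)[C@]1(C)CO[Si](C)(C)C(C)(C)C | intermediate
14 | methyl (13R)-19-(tert-butyldimethylsilyloxy)-3-oxo-ent-labd-7-en-15-oate | O=C1CC[C@]2(C)[C@H](CC=C(C)[C@H]2CC[C@@H](C)CC(=O)OC)[C@]1(C)CO[Si](C)(C)C(C)(C)C | intermediate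
15 | methyl (3S,13R)-19-(tert-butyldimethylsilyloxy)-3-hydroxy-ent-labd-7-en-15-oate (axial 3-OH) | O[C@H]1CC[C@]2(C)[C@H](CC=C(C)[C@H]2CC[C@@H](C)CC(=O)OC)[C@]1(C)CO[Si](C)(C)C(C)(C)C | intermediate
16 | (3S,13R)-19-(tert-butyldimethylsilyloxy)-3-hydroxy-ent-labd-7-en-15-oic acid | O[C@H]1CC[C@]2(C)[C@H](CC=C(C)[C@H]2CC[C@@H](C)CC(=O)O)[C@]1(C)CO[Si](C)(C)C(C)(C)C | intermediate
17 | mixed acetic anhydride of 18 | CC(=O)O[C@H]1CC[C@]2(C)[C@H](CC=C(C)[C@H]2CC[C@@H](C)CC(=O)OC(C)=O)[C@]1(C)CO[Si](C)(C)C(C)(C)C | intermediate
18 | (3S,13R)-3-acetoxy-19-(tert-butyldimethylsilyloxy)-ent-labd-7-en-15-oic acid | CC(=O)O[C@H]1CC[C@]2(C)[C@H](CC=C(C)[C@H]2CC[C@@H](C)CC(=O)O)[C@]1(C)CO[Si](C)(C)C(C)(C)C | intermediate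
19 | (3S,4R,5S,9R,10S,13R)-3-acetoxy-19-hydroxylabd-7-en-15-oic acid (CNP0138726.1) | CC(=O)O[C@H]1CC[C@]2(C)[C@H](CC=C(C)[C@H]2CC[C@@H](C)CC(=O)O)[C@]1(C)CO | target

**Step count and risks**
Total step count: 14. Longest linear sequence: 13 steps (steps 1–3 and 5–14, from andrographolide).

Steps most likely to fail:

1. Step 5. The cross-coupling may be swamped by homo-coupling of either ester, or the C11 radical may be lost by reduction or by 1,2-acyl shift before nickel captures it. The fallback sets out from 4 and 6 and returns at 8, and makes the same bond by conjugate addition instead of radical–radical union. Kochi oxidative decarboxylation of 4 (Pb(OAc)4, Cu(OAc)2 cat., pyridine, benzene, 80 °C) should give the exocyclic enone 3,19-O-isopropylidene-12,13,14,15,16,17-hexanor-ent-labd-9(11)-en-8-one F1, in which C11 is the β-carbon of the C8 ketone. Suárez iododecarboxylation of 6 (PhI(OAc)2, I2, hν) should give methyl (S)-4-iodo-3-methylbutanoate F2. Luche-type radical conjugate addition of F2 to F1 (Zn, CuI, EtOH/H2O, sonication) forms C11–C12. Protonation of the resulting enolate and brief DBU equilibration should place the C9 side chain equatorial, which is compound 8.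

2. Step 11. Facial selectivity may be poor if the axial CH2OTBS group on C4 obstructs the equatorial approach of the bulky hydride, leaving the equatorial alcohol 13 as a co-product. The fallback sets out from 14 and returns at 15, and replaces steric control by intramolecular delivery. Desilylation of 14 (HF·pyridine) should give methyl (13R)-19-hydroxy-3-oxo-ent-labd-7-en-15-oate F3. Hydroxyl-directed reduction (Evans–Saksena conditions, Me4NBH(OAc)3, AcOH/MeCN, −20 °C) delivers hydride from the face of the axial C19 oxygen and should give the 1,3-anti diol methyl (3S,13R)-3,19-dihydroxy-ent-labd-7-en-15-oate F4 with the axial 3-OH. Selective silylation of the primary hydroxyl (TBSCl, imidazole) then gives 15.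

3. Step 6. Enolisation may not be fully regioselective (C9 instead of C7), or the ester may compete, which would misplace the alkene. The fallback sets out from 8 and returns at 11, and builds the alkene without an enolate. Wittig methylenation of the ketone (Ph3P=CH2, THF, 0 °C→rt; esters are inert) should give methyl (13R)-3,19-O-isopropylidene-ent-labd-8(17)-en-15-oate F5. Cobalt-salen/PhSiH3 hydrogen-atom-transfer isomerisation should then move the exocyclic alkene one position into the ring at C7=C8, because the accessible C7–H is abstracted in preference to the C9–H buried beside C10. This gives 11.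

**Further compounds**
F1 | step 5 | 3,19-O-isopropylidene-12,13,14,15,16,17-hexanor-ent-labd-9(11)-en-8-one | CC3(C)O[C@@H]1CC[C@]2(C)[C@H](CCC(=O)C2=C)[C@]1(C)CO3
F2 | step 5 | methyl (S)-4-iodo-3-methylbutanoate | COC(=O)C[C@H](C)CI
F3 | step 11 | methyl (13R)-19-hydroxy-3-oxo-ent-labd-7-en-15-oate | O=C1CC[C@]2(C)[C@H](CC=C(C)[C@H]2CC[C@@H](C)CC(=O)OC)[C@]1(C)CO
F4 | step 11 | methyl (3S,13R)-3,19-dihydroxy-ent-labd-7-en-15-oate (axial 3-OH) | O[C@H]1CC[C@]2(C)[C@H](CC=C(C)[C@H]2CC[C@@H](C)CC(=O)OC)[C@]1(C)CO
F5 | step 6 | methyl (13R)-3,19-O-isopropylidene-ent-labd-8(17)-en-15-oate | CC3(C)O[C@@H]1CC[C@]2(C)[C@H](CCC(=C)[C@H]2CC[C@@H](C)CC(=O)OC)[C@]1(C)CO3
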